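## The problem

The target joins an enolised 2-acetylcyclohexane-1,3,5-trione (ring A) through a spiro carbon to a trans-fused hydrindane. Ring A is numbered C1 (spiro), C2 (carbonyl next to the acetyl-bearing C3), C4 (enol), C5 (bis-prenylated) and C6 (carbonyl). Ring B is C1–C1'H2–C2'H–C6'H–C7'(CH3)(OH)–C8'H2 and ring C is C2'–C3'(CH3)(OH)–C4'H2–C5'H2–C6'. There are five stereocentres (C1, C2', C3', C6', C7'). C3' is an isolated quaternary carbinol that can be bought and can steer C2'. C2' and the chair of ring B can steer the spiro centre C1. C6' is epimerisable as long as C7' is a ketone and can be left to equilibrium. C7' has to come last. Its methyl group is axial and 1,3-syn to the axial C2 carbon of ring A, so a carbon nucleophile cannot be delivered to a C7' ketone from the required face. Ring A is a strong vinylogous acid that binds metals and is opened by hot hydroxide (retro-Claisen at the non-enolisable diketone), and its O2 oxygen sits over ring B where it can capture a C7' cation. The two tertiary alcohols ionise under acid, and the prenyl alkenes tolerate neither oxidants, hydrogen-atom transfer nor hydrogenation. The feature that opens the route is that C1'=C2'–C3'(CH3)(O)–C4'–C5'–C6' is the skeleton of (R)-linalool without its isopropylidene end, and that C1 is the ring carbon of an acylphloroglucinol. A radical at C6', made possible by a C7' ketone, can therefore add to the vinyl group and pass its spin to C1', which is placed to attack C1 and dearomatise ring A.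

## Retrosynthesis

**C5–prenyl bonds (26 to 23 and 24).** The two C5–CH2 bonds are cut first. The prenyl alkenes would not survive the hydration of the C7' alkene or the hydrogenolysis that unveils ring A, so they must be the last atoms added. In 23, C1 is quaternary and C3 is tied up in the acyl enolate, so C5 is the only doubly activated CH2. The forward step asks for C- over O-alkylation, twice, at one carbon.

**Ring A protection (23 to 21).** No skeletal bond is cut here. Ring A is carried from the arene stage as a bis(benzyl enol ether) and O3' as a triethylsilyl ether. Benzyl was chosen over methyl because a vinylogous benzyl ester leaves by neutral hydrogenolysis, whereas removing two methyl enol ethers would need acid (a risk to the tertiary alcohols) or hydroxide (a risk of retro-Claisen). The forward step must leave the tertiary alcohols alone.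

**C7' carbinol (21 to 19 to 18).** The C7'–O bond is cut, not the C7'–CH3 bond. Addition of a methyl nucleophile to the C7' ketone of 18 would come from the equatorial face and give the wrong epimer. The ketone is therefore first methylenated (19) and oxygen is then brought to the tertiary centre from the open equatorial face. A radical hydration is preferred to a cationic one because a C7' cation could be captured from the axial side by the ring A oxygen. The precursor 18 is simpler by one stereocentre.

**Rings B and C (18 to 16).** The C6'–C2' and C1'–C1 bonds are cut together. This removes two rings and three stereocentres and leads back to an acyclic aryl α-bromoketone whose only stereocentre is the linalool carbinol. Cutting C1'–C1 alone (a polar dearomatising alkylation) or C6'–C2' alone would each need a separately functionalised C1'. The forward cascade must close in the 5-exo and ipso modes and control C2' and C1. The ortho oxygens are capped (O2 benzyl, O6 triisopropylsilyl) so that no free phenol sits beside the α-bromoketone. The bulky O6 silyl group also differentiates C6 from C2 and leaves as a silyl cation, which makes C6 the ketone.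

**C6'–Br and C6'–C7' (16 to 15 to 14 to 12 and 4).** The bromide is traced to the hydroxyl of ketol 15, and the C6'–C7' bond to the addition of a C7' acyl anion equivalent (dithiane 12) to the C6' aldehyde 4. This cut fixes the position of the bromine by construction. The neighbouring option, alkylating a simple ketone and brominating it, would have to choose between three enolisable positions, and electrophilic bromine would attack the arene. The forward addition must tolerate the aryl methyl ketone.

**C6' aldehyde (4 to 2 to 1).** The C6=C7 bond of (R)-linalool is cut by ozonolysis after silylation of the tertiary alcohol. The vinyl group must survive, which the much higher reactivity of the trisubstituted alkene should allow.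

**Aryl dithiane (12 to 11 to 9 to 8 to 7 to 6 to 5).** The C1–C8' bond is traced to an aromatic Claisen rearrangement of the 4-O-allyl ether 7, which places the two-carbon arm next to the oxygen that becomes O6. The allyl group is cleaved to the aldehyde (11) and converted to the dithiane (12). Direct C-alkylation of 5 would be shorter but gives mixtures and no differentiation of the three oxygens. The sequence O-allylation (6), benzylation (7), rearrangement (8) and silylation (9) sets the pattern O2/O4 benzyl and O6 silyl without any selective deprotection.

## Roads not taken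

**Alternative 1:** Ring C is cut from a cyclopentanone. A CuBr·SMe2/chiral ferrocenyl diphosphine catalyst adds an isopropenyl Grignard reagent to the parent five-membered enone (C6'–C7' bond), and the magnesium enolate is captured by a methylenemalonate trans to the new group (C2'–C1' bond) to give A1. In A1 the ketone carbon is C3', the isopropenyl group is C7' with C8', and the malonate carbon is the future C1.
- Merits: the absolute configuration comes from a catalyst; the trans relation of C2' and C6' is set directly by the anti trapping, whereas the chosen plan leaves C6' to an equilibrium; methyl addition to the C3' ketone anti to the side chain should give the right carbinol.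
- Weak points: ring A has to be built atom by atom on the malonate (two acylations, the acetyl group, two prenyl groups). Its two ester arms differ only through remote centres, so the spiro centre is not controlled when ring A is desymmetrised. Ring B must still be closed through C8'–C1 with the C7' carbinol set on an open chain.
- Comparison: for rings B and C this road is the more certain one. The chosen plan sets against it that ring A arrives complete from one commercial arene and that the spiro centre is fixed in the same operation that closes ring B.

**Alternative 2:** Ring C is cut at C2'–C6' and C7'–O. Ph3PAuNTf2 in wet dioxane activates the terminal alkyne of a linalool-type 1,6-enyne, the trisubstituted alkene attacks in the 5-exo-dig mode, and water captures the tertiary cation, giving A2 with C3', C6' and C7' set and an exocyclic methylene at C2'.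
- Merits: the C7' tertiary alcohol, the hardest centre of the chosen plan, is set stereospecifically by anti addition across an alkene of defined geometry, in the step that forms ring C. In this respect the road is better, and the chosen plan has to answer with a two-step methylenation and hydration whose outcome rests on steric shielding.
- Weak points: the face of attack is steered only by a quaternary carbinol with two groups of similar size. C2' is left trigonal and must be set later. Ring B and the spiro centre need two bonds to C1 by double alkylation of a ring A trione, one of them at the neopentyl C8', with O-alkylation as competitor and no handle on the spiro configuration.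
- Comparison: the chosen plan makes both bonds of ring B that Alternative 2 leaves open, and sets C2' and C1 while doing so.

**Alternative 3:** The C1'–C2' and O–C3' bonds are cut. Oxidation of the C1-methyl trione with TEMPO and Ag2O gives the ortho-quinone methide (O=C2–C1=C1'), which adds across the trisubstituted alkene of a methylcyclopentene to give the dihydropyran A3.
- Merits: it is the most convergent road. Ring A is complete with acetyl and prenyl groups before the union, the suprafacial addition puts the oxygen on C3' cis to C1' as required, and no chiral tertiary alcohol has to be bought. In convergence and in the C2'/C3' relation it is equal or better.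
- Weak points: the heterodiene can use O2 or O6, which later decides the spiro configuration. The face of addition is steered by one substituent. In A3, C1 is still trigonal, so the enol ether must be hydrolysed and ring B closed through C1–C8' onto a centre flanked by two carbonyls. The C7' carbinol problem is untouched, and the prenyl groups are exposed to the oxidant.
- Comparison: the spiro centre and ring B, the core of the problem, are postponed, while the chosen key step forms exactly these.

Key step: step 12

Assumption: the C6' carbinol/bromide centre of 14, 15 and 16 is carried as a mixture of epimers, which is harmless because C6' becomes a planar radical in step 12. Descriptors of spiro compounds use the locants defined above and the tautomers drawn.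

## Route

Step 1
Reactants: 1 (R)-linalool
Product: 2 (3R)-3,7-dimethyl-3-(triethylsilyloxy)octa-1,6-diene
Conditions: TESOTf, 2,6-lutidine, CH2Cl2, −78 → 0 °C
Reagents that add atoms: triethylsilyl trifluoromethanesulfonate, CC[Si](CC)(CC)OS(=O)(=O)C(F)(F)F
Why: Silylation of a tertiary allylic alcohol with a silyl triflate and a hindered pyridine is routine and touches no stereocentre. The ether prevents lactol formation after ozonolysis and should stand the organolithium, Appel and photoredox steps.

Step 2
Reactants: 2 (3R)-3,7-dimethyl-3-(triethylsilyloxy)octa-1,6-diene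
Product: 4 (4R)-4-methyl-4-(triethylsilyloxy)hex-5-enal, via ozonide 3 (not isolated)
Conditions: O3 (one equivalent, Sudan Red 7B end point), CH2Cl2, −78 °C; then PPh3, −78 °C → rt
Reagents that add atoms: ozone, [O-][O+]=O
Why: Ozonolysis with reductive work-up. Ozone should add far faster to the trisubstituted alkene than to the vinyl group beside the oxygenated quaternary carbon, and the dye end point stops the reaction at one equivalent.

Step 3
Reactants: 5 2,4,6-trihydroxyacetophenone
Product: 6 1-[4-(allyloxy)-2,6-dihydroxyphenyl]ethanone
Conditions: allyl bromide (1.0 equiv), K2CO3 (1.1 equiv), acetone, 56 °C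
Reagents that add atoms: allyl bromide, C=CCBr
Why: Williamson etherification. The 4-hydroxyl (para to the acetyl group) is the most acidic and the only one not chelated to the carbonyl, so one equivalent of halide should etherify it selectively.

Step 4
Reactants: 6 1-[4-(allyloxy)-2,6-dihydroxyphenyl]ethanone
Product: 7 1-[4-(allyloxy)-2,6-bis(benzyloxy)phenyl]ethanone
Conditions: BnBr (2.5 equiv), K2CO3 (3 equiv), DMF, 60 °C
Reagents that add atoms: benzyl bromide, BrCc1ccccc1
Why: Williamson benzylation of the two chelated hydroxyls under forcing conditions. Benzyl ethers stand base, organolithium and radical conditions and can later leave by neutral hydrogenolysis.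

Step 5
Reactants: 7 1-[4-(allyloxy)-2,6-bis(benzyloxy)phenyl]ethanone
Product: 8 1-[3-allyl-2,6-bis(benzyloxy)-4-hydroxyphenyl]ethanone
Conditions: N,N-diethylaniline, 190 °C, sealed tube
Reagents that add atoms: none
Why: Aromatic Claisen rearrangement. The allyl group can only move to the two equivalent ortho positions, giving the ring carbon that becomes C1, and the freed phenol oxygen becomes O6.

Step 6
Reactants: 8 1-[3-allyl-2,6-bis(benzyloxy)-4-hydroxyphenyl]ethanone
Product: 9 1-[3-allyl-2,6-bis(benzyloxy)-4-(triisopropylsilyloxy)phenyl]ethanone
Conditions: TIPSOTf, 2,6-lutidine, CH2Cl2, 0 °C → rt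
Reagents that add atoms: triisopropylsilyl trifluoromethanesulfonate, CC(C)[Si](C(C)C)(C(C)C)OS(=O)(=O)C(F)(F)F
Why: Silylation of the acidic phenol. The bulky O6 ether is the group that should differentiate C6 from C2 in step 12 and leave there as a silyl cation.

Step 7
Reactants: 9 1-[3-allyl-2,6-bis(benzyloxy)-4-(triisopropylsilyloxy)phenyl]ethanone
Product: 11 2-[3-acetyl-2,4-bis(benzyloxy)-6-(triisopropylsilyloxy)phenyl]acetaldehyde, via diol 10 (not isolated)
Conditions: OsO4 (2 mol %), NaIO4 (4 equiv), 2,6-lutidine, dioxane/H2O 3:1, rt
Reagents that add atoms: osmium tetroxide, O=[Os](=O)(=O)=O; sodium periodate, [Na+].[O-]I(=O)(=O)=O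
Why: Lemieux–Johnson cleavage (catalytic dihydroxylation, then periodate glycol cleavage). The lutidine buffer suppresses over-oxidation, and the acetyl-deactivated arene and the ethers should be inert.

Step 8
Reactants: 11 2-[3-acetyl-2,4-bis(benzyloxy)-6-(triisopropylsilyloxy)phenyl]acetaldehyde
Product: 12 1-[2,6-bis(benzyloxy)-3-(1,3-dithian-2-ylmethyl)-4-(triisopropylsilyloxy)phenyl]ethanone
Conditions: propane-1,3-dithiol, BF3·OEt2 (0.3 equiv), CH2Cl2, −20 °C
Reagents that add atoms: propane-1,3-dithiol, SCCCS
Why: Lewis acid dithioacetalisation. The aldehyde should react far faster than the aryl ketone flanked by two ortho substituents, and the dithiane carbon becomes the C7' acyl anion equivalent.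

Step 9
Reactants: 12 1-[2,6-bis(benzyloxy)-3-(1,3-dithian-2-ylmethyl)-4-(triisopropylsilyloxy)phenyl]ethanone; 4 (4R)-4-methyl-4-(triethylsilyloxy)hex-5-enal
Product: 14 1-{2,6-bis(benzyloxy)-3-[(2-{(4R)-1-hydroxy-4-methyl-4-(triethylsilyloxy)hex-5-en-1-yl}-1,3-dithian-2-yl)methyl]-4-(triisopropylsilyloxy)phenyl}ethanone, via dimetalated dithiane 13 (not isolated)
Conditions: KH (1.05 equiv), THF, 0 °C; t-BuLi (1.1 equiv), THF/HMPA 10:1, −78 °C; 4 (1.0 equiv), −78 °C; aq NH4Cl
Reagents that add atoms: none
Why: Corey–Seebach umpolung forms the C6'–C7' bond. The acetyl group is first masked in the flask as its potassium enolate (dihydrogen is the only by-product, so no acidic amine remains), then t-BuLi metalates the dithiane, whose anion is far more nucleophilic towards the aldehyde than the hindered enolate. The new carbinol centre is of no consequence.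

Step 10
Reactants: 14 dithiane carbinol (name as in step 9)
Product: 15 (6R)-1-[3-acetyl-2,4-bis(benzyloxy)-6-(triisopropylsilyloxy)phenyl]-3-hydroxy-6-methyl-6-(triethylsilyloxy)oct-7-en-2-one
Conditions: MeI (10 equiv), CaCO3 (5 equiv), MeCN/H2O 9:1, 45 °C
Reagents that add atoms: water, O
Why: Alkylative dithiane hydrolysis (S-methylation, then hydrolysis of the sulfonium salt) under carbonate buffer. It is non-oxidative, so the electron-rich arene, the vinyl group and both silyl ethers should be untouched.

Step 11
Reactants: 15 (6R)-1-[3-acetyl-2,4-bis(benzyloxy)-6-(triisopropylsilyloxy)phenyl]-3-hydroxy-6-methyl-6-(triethylsilyloxy)oct-7-en-2-one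
Product: 16 (6R)-1-[3-acetyl-2,4-bis(benzyloxy)-6-(triisopropylsilyloxy)phenyl]-3-bromo-6-methyl-6-(triethylsilyloxy)oct-7-en-2-one
Conditions: CBr4 (1.5 equiv), PPh3 (1.6 equiv), CH2Cl2, 0 °C
Reagents that add atoms: carbon tetrabromide, BrC(Br)(Br)Br
Why: Appel reaction. The oxyphosphonium ion is displaced by bromide in an SN2 step that the adjacent carbonyl accelerates. The neutral conditions avoid enolisation and put the halogen at C6' only, with no electrophilic bromine near the arene.

Step 12
Reactants: 16 (6R)-1-[3-acetyl-2,4-bis(benzyloxy)-6-(triisopropylsilyloxy)phenyl]-3-bromo-6-methyl-6-(triethylsilyloxy)oct-7-en-2-one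
Product: 18 (1R,2'S,3'R,6'R)-3-acetyl-2,4-bis(benzyloxy)-3'-methyl-3'-(triethylsilyloxy) spiro dienone (ring A cyclohexa-2,4-dien-6-one spiro at C1 to the trans-fused hydrindan-7'-one), via cis-fused C6' epimer 17 (not isolated)
Conditions: fac-Ir(ppy)3 (1 mol %), 2,6-lutidine (2 equiv), H2O (5 equiv), degassed MeCN (0.01 M), blue LEDs (450 nm), rt; then DBU (0.3 equiv), rt
Reagents that add atoms: none
Why: Photoexcited fac-Ir(ppy)3 reduces the C–Br bond to the electrophilic C6' α-keto radical, which closes ring C by 5-exo-trig addition to the vinyl group (C6'–C2' bond); the primary C1' radical then closes ring B by 6-exo ipso (spiro) attack on arene carbon C1, and the tris-oxygenated cyclohexadienyl radical is oxidised by the tetravalent iridium complex to an oxocarbenium ion that gives its O6 silyl group to water, so the cycle is redox-neutral. The closest known reaction type is the visible-light radical addition and ipso-cyclisation cascade of phenols and their ethers to spirocyclohexadienones, started by a standard 5-exo cyclisation of an α-halo ketone radical. C2' is set by C3': in the chair-like transition state the C3' methyl should lie pseudo-equatorial and the silyloxy group pseudo-axial, which puts C1' anti to the methyl. C1 is set by C2' and the ortho groups: in the chair-like closure of ring B the ortho carbon that ends axial lies gauche to C7', and the O6 triisopropylsilyl ether, whose isopropyl groups cover both faces, should avoid that place, leaving C2 (whose benzyloxy group can turn to the far face) axial. C6' forms as a mixture and DBU then equilibrates it through the C7' enol to the trans ring fusion, which is expected to be favoured as in the parent hydrindan-4-one. The step needs 5-exo over 6-endo closure (the carbonyl lies outside the forming ring and C3' is fully substituted), cyclisation over bromine-atom transfer or reduction (high dilution, no hydrogen donor) and ipso over ortho attack (both ortho carbons carry oxygen and ortho closure would give a seven-membered ring). No free phenol stands beside the α-bromoketone, which excludes chromanone and benzofuran formation.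

Step 13
Reactants: 18 spiro dienone ketone (name as in step 12)
Product: 19 (1R,2'S,3'R,6'R)-3-acetyl-2,4-bis(benzyloxy)-3'-methyl-7'-methylidene-3'-(triethylsilyloxy) spiro dienone
Conditions: Ph3PCH3Br (4 equiv), KOtBu (3.8 equiv), THF, 0 → 50 °C
Reagents that add atoms: methyltriphenylphosphonium bromide, C[P+](c1ccccc1)(c1ccccc1)c1ccccc1.[Br-]
Why: Wittig methylenation. The saturated C7' ketone is the only carbonyl that is not a vinylogous ester, and the acetyl group is at most enolised reversibly by the excess ylide. Methyl addition is avoided because it would enter from the equatorial face and give the C7' epimer.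

Step 14
Reactants: 19 7'-methylidene spiro dienone (name as in step 13)
Product: 21 (1R,2'S,3'R,6'R,7'R)-3-acetyl-2,4-bis(benzyloxy)-7'-hydroxy-3',7'-dimethyl-3'-(triethylsilyloxy) spiro dienone, via hydroperoxide 20 (not isolated)
Conditions: Co(acac)2 (20 mol %), PhSiH3 (2.5 equiv), O2 (1 atm), THF/i-PrOH 1:1, 0 °C → rt; then PPh3
Reagents that add atoms: dioxygen, O=O
Why: Mukaiyama hydration: a cobalt hydride transfers a hydrogen atom to the 1,1-disubstituted alkene, the tertiary C7' radical is captured by dioxygen and the hydroperoxide is reduced. Oxygen should enter from the open equatorial face because the axial face is covered by the axial C2 carbon of ring A with its oxygen and by 2'-H, which gives the equatorial hydroxyl and the axial methyl (7'R). The enol-ether alkenes of ring A are poor hydrogen-atom acceptors.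

Step 15
Reactants: 21 7'-carbinol spiro dienone (name as in step 14)
Product: 23 (1S,2'S,3'R,6'R,7'R)-3-acetyl-4,3',7'-trihydroxy-3',7'-dimethyl spiro trione (ring A 2-acetylcyclohexane-1,3,5-trione with C5H2), via triethylsilyl ether 22 (not isolated)
Conditions: H2 (1 atm), Pd/C (10 %), EtOAc, rt; filter; then TBAF (3 equiv), THF, rt; aq NH4Cl
Reagents that add atoms: none
Why: Hydrogenolysis of the two vinylogous benzyl esters frees the enolised triketone under neutral conditions, and no alkene is left to be reduced. Fluoride then removes the tertiary silyl ether without acid, so the tertiary alcohols are not put at risk.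

Step 16
Reactants: 23 spiro trione diol (name as in step 15); 24 prenyl bromide
Product: 26 CNP0266834.1 (1S,2'S,3'R,6'R,7'R), via 5-monoprenyl trione 25 (not isolated)
Conditions: 24 (2.6 equiv), 10 % aq KOH, 0 °C → rt; then dilute HCl
Reagents that add atoms: none
Why: Twofold C-alkylation of the dianion of the cyclic β-diketone at C5, the reaction type by which dearomatised acylphloroglucinols are bis-prenylated at one carbon. C3 is blocked as the acyl enolate and C1 is quaternary, so C5 is the only carbon nucleophile, and no stereocentre is formed.

## Compound list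

1 | (R)-linalool | C=C[C@](C)(O)CCC=C(C)C | starting material
2 | (3R)-3,7-dimethyl-3-(triethylsilyloxy)octa-1,6-diene | C=C[C@](C)(O[Si](CC)(CC)CC)CCC=C(C)C | intermediate
3 | ozonide (1,2,4-trioxolane) of the 6,7-alkene of 2 | C=C[C@](C)(O[Si](CC)(CC)CC)CCC1OOC(C)(C)O1 | intermediate
4 | (4R)-4-methyl-4-(triethylsilyloxy)hex-5-enal | C=C[C@](C)(O[Si](CC)(CC)CC)CCC=O | intermediate
5 | 2,4,6-trihydroxyacetophenone | CC(=O)c1c(O)cc(O)cc1O | starting material
6 | 1-[4-(allyloxy)-2,6-dihydroxyphenyl]ethanone | CC(=O)c1c(O)cc(OCC=C)cc1O | intermediate
7 | 1-[4-(allyloxy)-2,6-bis(benzyloxy)phenyl]ethanone | CC(=O)c1c(OCc2ccccc2)cc(OCC=C)cc1OCc1ccccc1 | intermediate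
8 | 1-[3-allyl-2,6-bis(benzyloxy)-4-hydroxyphenyl]ethanone | CC(=O)c1c(OCc2ccccc2)cc(O)c(CC=C)c1OCc1ccccc1 | intermediate
9 | 1-[3-allyl-2,6-bis(benzyloxy)-4-(triisopropylsilyloxy)phenyl]ethanone | CC(=O)c1c(OCc2ccccc2)cc(O[Si](C(C)C)(C(C)C)C(C)C)c(CC=C)c1OCc1ccccc1 | intermediate
10 | 1-[2,6-bis(benzyloxy)-3-(2,3-dihydroxypropyl)-4-(triisopropylsilyloxy)phenyl]ethanone | CC(=O)c1c(OCc2ccccc2)cc(O[Si](C(C)C)(C(C)C)C(C)C)c(CC(O)CO)c1OCc1ccccc1 | intermediate
11 | 2-[3-acetyl-2,4-bis(benzyloxy)-6-(triisopropylsilyloxy)phenyl]acetaldehyde | CC(=O)c1c(OCc2ccccc2)cc(O[Si](C(C)C)(C(C)C)C(C)C)c(CC=O)c1OCc1ccccc1 | intermediate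
12 | 1-[2,6-bis(benzyloxy)-3-(1,3-dithian-2-ylmethyl)-4-(triisopropylsilyloxy)phenyl]ethanone | CC(=O)c1c(OCc2ccccc2)cc(O[Si](C(C)C)(C(C)C)C(C)C)c(CC2SCCCS2)c1OCc1ccccc1 | intermediate
13 | potassium enolate and 2-lithio-1,3-dithiane derived from 12 | C=C(O[K])c1c(OCc2ccccc2)cc(O[Si](C(C)C)(C(C)C)C(C)C)c(CC2([Li])SCCCS2)c1OCc1ccccc1 | intermediate
14 | dithiane carbinol, (4R) in the hexenyl chain, epimers at the carbinol carbon | CC(=O)c1c(OCc2ccccc2)cc(O[Si](C(C)C)(C(C)C)C(C)C)c(CC2(SCCCS2)C(O)CC[C@@](C)(O[Si](CC)(CC)CC)C=C)c1OCc1ccccc1 | intermediate
15 | (6R)-1-[3-acetyl-2,4-bis(benzyloxy)-6-(triisopropylsilyloxy)phenyl]-3-hydroxy-6-methyl-6-(triethylsilyloxy)oct-7-en-2-one | CC(=O)c1c(OCc2ccccc2)cc(O[Si](C(C)C)(C(C)C)C(C)C)c(CC(=O)C(O)CC[C@@](C)(O[Si](CC)(CC)CC)C=C)c1OCc1ccccc1 | intermediate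
16 | (6R)-1-[3-acetyl-2,4-bis(benzyloxy)-6-(triisopropylsilyloxy)phenyl]-3-bromo-6-methyl-6-(triethylsilyloxy)oct-7-en-2-one | CC(=O)c1c(OCc2ccccc2)cc(O[Si](C(C)C)(C(C)C)C(C)C)c(CC(=O)C(Br)CC[C@@](C)(O[Si](CC)(CC)CC)C=C)c1OCc1ccccc1 | intermediate
17 | (1R,2'S,3'R,6'S) cis-fused C6' epimer of 18 | CC(=O)C1=C(OCc4ccccc4)[C@]2(C[C@H]3[C@H](CC[C@@]3(C)O[Si](CC)(CC)CC)C(=O)C2)C(=O)C=C1OCc5ccccc5 | intermediate
18 | (1R,2'S,3'R,6'R) spiro dienone: ring A 3-acetyl-2,4-bis(benzyloxy)cyclohexa-2,4-dien-6-one, spiro at C1 to the trans-fused 3'-methyl-3'-(triethylsilyloxy)hydrindan-7'-one, C2 axial and cis to 2'-H | CC(=O)C1=C(OCc4ccccc4)[C@]2(C[C@H]3[C@@H](CC[C@@]3(C)O[Si](CC)(CC)CC)C(=O)C2)C(=O)C=C1OCc5ccccc5 | intermediate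
19 | (1R,2'S,3'R,6'R) 7'-methylidene analogue of 18 | CC(=O)C1=C(OCc4ccccc4)[C@]2(C[C@H]3[C@@H](CC[C@@]3(C)O[Si](CC)(CC)CC)C(=C)C2)C(=O)C=C1OCc5ccccc5 | intermediate
20 | (1R,2'S,3'R,6'R,7'R) 7'-hydroperoxy-7'-methyl compound | CC(=O)C1=C(OCc4ccccc4)[C@]2(C[C@H]3[C@@H](CC[C@@]3(C)O[Si](CC)(CC)CC)[C@](C)(OO)C2)C(=O)C=C1OCc5ccccc5 | intermediate
21 | (1R,2'S,3'R,6'R,7'R) 7'-hydroxy-7'-methyl compound, methyl axial and cis to 2'-H | CC(=O)C1=C(OCc4ccccc4)[C@]2(C[C@H]3[C@@H](CC[C@@]3(C)O[Si](CC)(CC)CC)[C@](C)(O)C2)C(=O)C=C1OCc5ccccc5 | intermediate
22 | (1S,2'S,3'R,6'R,7'R) spiro trione with 3'-O-triethylsilyl ether | CC(=O)C1=C(O)CC(=O)[C@@]2(C[C@H]3[C@@H](CC[C@@]3(C)O[Si](CC)(CC)CC)[C@](C)(O)C2)C1=O | intermediate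
23 | (1S,2'S,3'R,6'R,7'R) spiro trione diol with C5H2 | CC(=O)C1=C(O)CC(=O)[C@@]2(C[C@H]3[C@@H](CC[C@@]3(C)O)[C@](C)(O)C2)C1=O | intermediate
24 | prenyl bromide (1-bromo-3-methylbut-2-ene) | CC(C)=CCBr | starting material
25 | 5-monoprenyl spiro trione diol, C5 unassigned | CC(=O)C1=C(O)C(CC=C(C)C)C(=O)[C@@]2(C[C@H]3[C@@H](CC[C@@]3(C)O)[C@](C)(O)C2)C1=O | intermediate
26 | CNP0266834.1, (1S,2'S,3'R,6'R,7'R) | CC(=O)C1=C(O)C(CC=C(C)C)(CC=C(C)C)C(=O)[C@@]2(C[C@H]3[C@@H](CC[C@@]3(C)O)[C@](C)(O)C2)C1=O | target

## Step count and least certain steps

Total: 16 steps. Longest linear sequence: 14 steps (5 to 26, steps 3 to 16); the linalool branch (steps 1 and 2) joins at step 9.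

**Step 12 (key step).**
- What may go wrong: poor facial selectivity in the 5-exo closure (C2' against C3') or at the spiro centre; diversion of the primary C1' radical by bromine-atom transfer or by a 1,5-hydrogen shift from C8' before the slow attack on the hindered arene carbon; an unfavourable cis/trans equilibrium at C6'.
- Fallback: the two closures are separated and the second is made polar. From 16, atom-transfer radical cyclisation with CuBr (monovalent copper) and tris(2-pyridylmethyl)amine should give the bromomethyl cyclopentyl ketone F1. CsF in DMF then removes the O6 silyl group, and the ortho carbon C1 of the phenoxide displaces the primary bromide in a 6-exo-tet dearomatising C-alkylation (O-alkylation would need an eight-membered ring). After DBU the route is rejoined at 18.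

**Step 9.**
- What may go wrong: proton transfer from the acetyl group to the dithiane anion if enolate formation is incomplete, or a competing aldol addition of the enolate to 4.
- Fallback: the ketone is masked covalently. From 12, TESOTf and Et3N give the silyl enol ether F2; t-BuLi and 4 then give the adduct F3; a citric acid work-up cleaves the enol ether and returns the route at 14.

**Step 14.**
- What may go wrong: low facial selectivity in the capture of the C7' radical, or hydrogen-atom transfer to the ring A enol ethers.
- Fallback: an ionic Markovnikov hydration. From 19, Hg(OAc)2 in THF/H2O should add water at C7' from the equatorial face to give the organomercurial F4 (ring A has no free enol oxygen at this stage to compete); NaBH4 in aqueous NaOH at 0 °C removes mercury and returns the route at 21.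

**Step 16.**
- What may go wrong: O-alkylation, a stalled second alkylation, or retro-Claisen opening of ring A in aqueous base.
- Fallback: from 23, Pd(PPh3)4 (zerovalent palladium) and allyl methyl carbonate give the 5,5-diallyl trione F5 by C-selective allylation; cross-metathesis with 2-methylbut-2-ene and the second-generation Grubbs catalyst then gives 26.

**Step 2.**
- What may go wrong: over-ozonolysis at the vinyl group.
- Fallback: from 2, mCPBA epoxidises only the trisubstituted alkene to the epoxide F6, and H5IO6 cleaves it to 4.

## Further compounds

F1 | step 12 | 1-[3-acetyl-2,4-bis(benzyloxy)-6-(triisopropylsilyloxy)phenyl]-3-[2-(bromomethyl)-3-methyl-3-(triethylsilyloxy)cyclopentyl]propan-2-one, bromomethyl cis to the silyloxy group, C6' epimers | CC(=O)c1c(OCc2ccccc2)cc(O[Si](C(C)C)(C(C)C)C(C)C)c(CC(=O)C2CC[C@@](C)(O[Si](CC)(CC)CC)[C@H]2CBr)c1OCc1ccccc1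
F2 | step 9 | triethylsilyl enol ether of 12 | C=C(O[Si](CC)(CC)CC)c1c(OCc2ccccc2)cc(O[Si](C(C)C)(C(C)C)C(C)C)c(CC2SCCCS2)c1OCc1ccccc1
F3 | step 9 | triethylsilyl enol ether of 14 | C=C(O[Si](CC)(CC)CC)c1c(OCc2ccccc2)cc(O[Si](C(C)C)(C(C)C)C(C)C)c(CC2(SCCCS2)C(O)CC[C@@](C)(O[Si](CC)(CC)CC)C=C)c1OCc1ccccc1
F4 | step 14 | 7'-hydroxy-7'-[(acetoxymercurio)methyl] analogue of 21 | CC(=O)C1=C(OCc4ccccc4)[C@]2(C[C@H]3[C@@H](CC[C@@]3(C)O[Si](CC)(CC)CC)[C@](C[Hg]OC(C)=O)(O)C2)C(=O)C=C1OCc5ccccc5
F5 | step 16 | 5,5-diallyl analogue of 26 | CC(=O)C1=C(O)C(CC=C)(CC=C)C(=O)[C@@]2(C[C@H]3[C@@H](CC[C@@]3(C)O)[C@](C)(O)C2)C1=O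
F6 | step 2 | 6,7-epoxide of 2, epimers at the epoxide | C=C[C@](C)(O[Si](CC)(CC)CC)CCC1OC1(C)C
A1 | alternative 1 | dimethyl 2-[(trans-2-oxo-5-isopropenylcyclopentyl)methyl]malonate | COC(=O)C(C[C@H]1[C@@H](CCC1=O)C(C)=C)C(=O)OC
A2 | alternative 2 | methylenecyclopentane with C3', C6' and C7' set (3'-O-triethylsilyl, 8'-O-pivaloyl) | C=C1[C@@H](CC[C@@]1(C)O[Si](CC)(CC)CC)[C@](C)(O)COC(=O)C(C)(C)C
A3 | alternative 3 | pyran-fused adduct of ring A and ring C | CC(=O)C1=C(O)C(CC=C(C)C)(CC=C(C)C)C(=O)C2=C1O[C@]3(C)CC[C@@H](C4(C)OCCO4)[C@@H]3C2
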